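**Plan**

- Retrosynthesis first cuts the depside C(=O)–O bond between the ring A carboxyl and the ring B 4-oxygen. Both side-chain ketones are traced back to 1,1-disubstituted alkenes (C=O from C=CH2).
- In each ring the aryl–CH2 bond and the adjacent aryl–CO2H bond are then cut together. Ring A carries CO2H on C1, oxygen on C2 and the side-chain CH2 on C6. This is the pattern a 3-alkoxyaryne gives when a carbon nucleophile enters at the far aryne carbon and CO2 at the near one. Ring B (C1 CO2H, C2 OMe, C6 CH2) repeats it.
- Forward order: allylic Grignard reagent (steps 1–3); ring A acid by aryne/Grignard/CO2 coupling (steps 4–5); ring B phenol by the same coupling, benzyl ester formation and desilylation (steps 6–9); esterification joins the halves (step 10); both alkenes are cleaved to ketones (step 11); hydrogenolysis frees phenols and acid (step 12).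
- No ring is built, since both benzene rings are bought. The target has no stereocentre and no stereogenic double bond, so no stereocontrol is needed.

Key step: step 5

Remark: Grignard reagent 6 is kept as a titrated THF solution and counted as the product of step 3; the target is aimed at in its open keto acid form.

**Route**

Step 1
Reactants: 1 prop-2-yn-1-ol (propargyl alcohol); 2 pentylmagnesium bromide
Product: 4 2-methylideneheptan-1-ol, via alkenylmagnesium alkoxide 3 (not isolated)
Conditions: 2 (2.5 equiv), CuI (10 mol %), Et2O, −10 °C to rt; then 1 M HCl, 0 °C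
Reagents that add atoms: none
Why: Copper-catalysed anti-carbomagnesiation of the propargylic magnesium alkoxide places pentyl on C2 and magnesium on C3 in a five-membered chelate (3), and protonolysis of the alkenyl–magnesium bond should give the 2-substituted allylic alcohol, a reaction type established for primary alkyl Grignard reagents.

Step 2
Reactants: 4 2-methylideneheptan-1-ol
Product: 5 2-(chloromethyl)hept-1-ene
Conditions: NCS, Me2S, CH2Cl2, −20 °C to 0 °C
Reagents that add atoms: N-chlorosuccinimide, O=C1CCC(=O)N1Cl
Why: Corey–Kim chlorination, in which chloride displaces the alkoxysulfonium ion under non-acidic conditions; the allyl unit is symmetric about C2, so even allyl-transposed substitution gives the same chloride.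

Step 3
Reactants: 5 2-(chloromethyl)hept-1-ene
Product: 6 (2-methylideneheptyl)magnesium chloride (titrated THF solution)
Conditions: Mg turnings (3 equiv, I2-activated), THF, 0 °C, slow addition
Reagents that add atoms: magnesium, [Mg]
Why: Grignard formation by insertion of magnesium into the allylic C–Cl bond is standard for 2-substituted allyl chlorides, and low temperature, dilution and excess metal hold back Wurtz coupling.

Step 4
Reactants: 7 5-bromobenzene-1,3-diol (5-bromoresorcinol)
Product: 8 1,3-bis(benzyloxy)-5-bromobenzene
Conditions: BnBr (2.2 equiv), K2CO3, DMF, rt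
Reagents that add atoms: benzyl bromide, BrCc1ccccc1
Why: Williamson etherification of both phenols; benzyl ethers should tolerate the amide base and the Grignard reagent of step 5 and leave by hydrogenolysis in the last step.

Step 5
Reactants: 8 1,3-bis(benzyloxy)-5-bromobenzene; 6 (2-methylideneheptyl)magnesium chloride; 9 carbon dioxide
Product: 13 2,4-bis(benzyloxy)-6-(2-methylideneheptyl)benzoic acid, via aryllithium 10 (not isolated), via 3,5-bis(benzyloxy)benzyne 11 (not isolated), via arylmagnesium chloride 12 (not isolated)
Conditions: 8 and 6 (2.5 equiv) premixed in THF, −78 °C; lithium 2,2,6,6-tetramethylpiperidide (LiTMP, 1.3 equiv, from TMPH and n-BuLi) added dropwise, −78 °C to rt; CO2 (gas), −78 °C to rt; 0.5 M HCl, 0 °C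
Reagents that add atoms: none
Why: LiTMP removes the ring proton between bromine and a benzyloxy group (lithiation between the two ether oxygens cannot expel bromide and returns to the pool by proton exchange with TMPH), loss of LiBr from 10 gives aryne 11, Grignard reagent 6 adds across the strained triple bond (carbomagnesiation) and CO2 carboxylates the arylmagnesium 12, so the aryl–CH2 and aryl–CO2H bonds form on neighbouring carbons in one flask. The closest known reaction type is the three-component coupling of 3-alkoxyarynes with 2-substituted allylmagnesium halides and an electrophile such as CO2. No ring closes and no stereocentre is created. The step needs regioselective addition to the unsymmetrical aryne: the in-plane, inductively withdrawing C–O bond beside the triple bond makes the remote aryne carbon (the former C–Br carbon) the electrophilic one and stabilises the carbanion developing next to oxygen, so carbon enters meta to that ether and magnesium, then CO2, ortho to it. The two termini of the 2-pentylallyl nucleophile are equivalent, so direct and allyl-transposed attack give the same side chain, whose 1,1-disubstituted alkene is the masked ketone.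

Step 6
Reactants: 14 3-fluoro-5-methoxyphenol
Product: 15 (3-fluoro-5-methoxyphenoxy)tri(propan-2-yl)silane
Conditions: TIPSCl, imidazole, DMF, rt
Reagents that add atoms: chlorotri(propan-2-yl)silane, CC(C)[Si](Cl)(C(C)C)C(C)C
Why: Imidazole-promoted silylation gives a bulky silyl ether that neither coordinates butyllithium nor leaves its ortho positions accessible, which should steer the lithiation of step 7 to the carbon between fluorine and methoxy.

Step 7
Reactants: 15 (3-fluoro-5-methoxyphenoxy)tri(propan-2-yl)silane; 6 (2-methylideneheptyl)magnesium chloride; 9 carbon dioxide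
Product: 19 2-methoxy-6-(2-methylideneheptyl)-4-[(triisopropylsilyl)oxy]benzoic acid, via aryllithium 16 (not isolated), via 3-methoxy-5-(triisopropylsilyloxy)benzyne 17 (not isolated), via arylmagnesium chloride 18 (not isolated)
Conditions: n-BuLi (1.05 equiv), THF, −78 °C; 6 (2.5 equiv), −78 °C to rt; CO2 (gas), −78 °C to rt; 0.5 M HCl, 0 °C
Reagents that add atoms: none
Why: Directed ortho-lithiation between fluorine and methoxy gives 16, which loses LiF on warming to aryne 17; Grignard reagent 6 then adds at the aryne carbon remote from methoxy and CO2 carboxylates arylmagnesium 18 next to it, the same three-component aryne coupling as step 5 in the variant known for 3,5-dialkoxyfluorobenzenes.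

Step 8
Reactants: 19 2-methoxy-6-(2-methylideneheptyl)-4-[(triisopropylsilyl)oxy]benzoic acid
Product: 20 benzyl 2-methoxy-6-(2-methylideneheptyl)-4-[(triisopropylsilyl)oxy]benzoate
Conditions: BnBr, KHCO3, DMF, rt
Reagents that add atoms: benzyl bromide, BrCc1ccccc1
Why: Carboxylate O-alkylation (SN2 at benzyl bromide) esterifies the doubly ortho-substituted acid without attack at its hindered carbonyl, and hydrogencarbonate is too weak a base to cleave the aryl silyl ether.

Step 9
Reactants: 20 benzyl 2-methoxy-6-(2-methylideneheptyl)-4-[(triisopropylsilyl)oxy]benzoate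
Product: 21 benzyl 4-hydroxy-2-methoxy-6-(2-methylideneheptyl)benzoate
Conditions: Bu4NF (TBAF), AcOH, THF, 0 °C
Reagents that add atoms: none
Why: Fluoride-mediated desilylation, driven by the strong Si–F bond, frees the 4-hydroxyl, with acetic acid buffering the phenoxide so that benzyl ester and alkene are left alone.

Step 10
Reactants: 13 2,4-bis(benzyloxy)-6-(2-methylideneheptyl)benzoic acid; 21 benzyl 4-hydroxy-2-methoxy-6-(2-methylideneheptyl)benzoate
Product: 22 4-[(benzyloxy)carbonyl]-3-methoxy-5-(2-methylideneheptyl)phenyl 2,4-bis(benzyloxy)-6-(2-methylideneheptyl)benzoate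
Conditions: DCC, DMAP, CH2Cl2, 0 °C to rt
Reagents that add atoms: none
Why: Steglich esterification, in which DMAP passes the acyl group of the carbodiimide-activated acid to the unhindered phenol oxygen; the 1,1-disubstituted alkene, unlike the ketone it masks, cannot cyclise onto the activated carboxyl to an isocoumarin.

Step 11
Reactants: 22 4-[(benzyloxy)carbonyl]-3-methoxy-5-(2-methylideneheptyl)phenyl 2,4-bis(benzyloxy)-6-(2-methylideneheptyl)benzoate
Product: 23 4-[(benzyloxy)carbonyl]-3-methoxy-5-(2-oxoheptyl)phenyl 2,4-bis(benzyloxy)-6-(2-oxoheptyl)benzoate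
Conditions: OsO4 (2 mol %), NaIO4 (4.4 equiv), 2,6-lutidine, 1,4-dioxane/H2O (3:1), rt
Reagents that add atoms: osmium tetroxide, O=[Os](=O)(=O)=O; sodium periodate, [Na+].[O-]I(=O)(=O)=O
Why: Lemieux–Johnson oxidation, in which catalytic OsO4 dihydroxylates both unhindered 1,1-disubstituted alkenes and NaIO4 cleaves the diols and regenerates the catalyst, 2,6-lutidine suppressing over-oxidation while the fully protected arenes and the three esters stay inert.

Step 12
Reactants: 23 4-[(benzyloxy)carbonyl]-3-methoxy-5-(2-oxoheptyl)phenyl 2,4-bis(benzyloxy)-6-(2-oxoheptyl)benzoate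
Product: 24 arthonioic acid, 4-{[2,4-dihydroxy-6-(2-oxoheptyl)benzoyl]oxy}-2-methoxy-6-(2-oxoheptyl)benzoic acid
Conditions: H2 (1 atm), 10% Pd/C (palladium on carbon), EtOAc, rt
Reagents that add atoms: none
Why: Catalytic hydrogenolysis removes the two aryl benzyl ethers and the benzyl ester in one neutral operation, which should leave the depside ester and the two non-conjugated ketones intact and avoids acid- or base-induced cyclisation of the 2-oxoheptyl benzoates to isocoumarins.

**Compound list**

1 | prop-2-yn-1-ol (propargyl alcohol) | C#CCO | starting material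
2 | pentylmagnesium bromide | CCCCC[Mg]Br | starting material
3 | bromomagnesium (2Z)-3-(bromomagnesio)-2-pentylprop-2-en-1-olate | CCCCC/C(CO[Mg]Br)=C/[Mg]Br | intermediate
4 | 2-methylideneheptan-1-ol | CCCCCC(=C)CO | intermediate
5 | 2-(chloromethyl)hept-1-ene | CCCCCC(=C)CCl | intermediate
6 | (2-methylideneheptyl)magnesium chloride | CCCCCC(=C)C[Mg]Cl | intermediate
7 | 5-bromobenzene-1,3-diol (5-bromoresorcinol) | Oc1cc(O)cc(Br)c1 | starting material
8 | 1,3-bis(benzyloxy)-5-bromobenzene | Brc1cc(OCc2ccccc2)cc(OCc2ccccc2)c1 | intermediate
9 | carbon dioxide | O=C=O | starting material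
10 | [2,4-bis(benzyloxy)-6-bromophenyl]lithium | [Li]c1c(Br)cc(OCc2ccccc2)cc1OCc1ccccc1 | intermediate
11 | 3,5-bis(benzyloxy)benzyne | C1#CC(OCc2ccccc2)=CC(OCc2ccccc2)=C1 | intermediate
12 | [2,4-bis(benzyloxy)-6-(2-methylideneheptyl)phenyl]magnesium chloride | Cl[Mg]c1c(CC(=C)CCCCC)cc(OCc2ccccc2)cc1OCc1ccccc1 | intermediate
13 | 2,4-bis(benzyloxy)-6-(2-methylideneheptyl)benzoic acid | CCCCCC(=C)Cc1cc(OCc2ccccc2)cc(OCc2ccccc2)c1C(=O)O | intermediate
14 | 3-fluoro-5-methoxyphenol | COc1cc(O)cc(F)c1 | starting material
15 | (3-fluoro-5-methoxyphenoxy)tri(propan-2-yl)silane | COc1cc(F)cc(O[Si](C(C)C)(C(C)C)C(C)C)c1 | intermediate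
16 | {2-fluoro-6-methoxy-4-[(triisopropylsilyl)oxy]phenyl}lithium | [Li]c1c(F)cc(O[Si](C(C)C)(C(C)C)C(C)C)cc1OC | intermediate
17 | 3-methoxy-5-[(triisopropylsilyl)oxy]benzyne | C1#CC(OC)=CC(O[Si](C(C)C)(C(C)C)C(C)C)=C1 | intermediate
18 | {2-methoxy-6-(2-methylideneheptyl)-4-[(triisopropylsilyl)oxy]phenyl}magnesium chloride | Cl[Mg]c1c(CC(=C)CCCCC)cc(O[Si](C(C)C)(C(C)C)C(C)C)cc1OC | intermediate
19 | 2-methoxy-6-(2-methylideneheptyl)-4-[(triisopropylsilyl)oxy]benzoic acid | CCCCCC(=C)Cc1cc(O[Si](C(C)C)(C(C)C)C(C)C)cc(OC)c1C(=O)O | intermediate
20 | benzyl 2-methoxy-6-(2-methylideneheptyl)-4-[(triisopropylsilyl)oxy]benzoate | CCCCCC(=C)Cc1cc(O[Si](C(C)C)(C(C)C)C(C)C)cc(OC)c1C(=O)OCc1ccccc1 | intermediate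
21 | benzyl 4-hydroxy-2-methoxy-6-(2-methylideneheptyl)benzoate | CCCCCC(=C)Cc1cc(O)cc(OC)c1C(=O)OCc1ccccc1 | intermediate
22 | 4-[(benzyloxy)carbonyl]-3-methoxy-5-(2-methylideneheptyl)phenyl 2,4-bis(benzyloxy)-6-(2-methylideneheptyl)benzoate | CCCCCC(=C)Cc1cc(OCc2ccccc2)cc(OCc2ccccc2)c1C(=O)Oc1cc(CC(=C)CCCCC)c(C(=O)OCc2ccccc2)c(OC)c1 | intermediate
23 | 4-[(benzyloxy)carbonyl]-3-methoxy-5-(2-oxoheptyl)phenyl 2,4-bis(benzyloxy)-6-(2-oxoheptyl)benzoate | CCCCCC(=O)Cc1cc(OCc2ccccc2)cc(OCc2ccccc2)c1C(=O)Oc1cc(CC(=O)CCCCC)c(C(=O)OCc2ccccc2)c(OC)c1 | intermediate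
24 | arthonioic acid | CCCCCC(=O)Cc1cc(O)cc(O)c1C(=O)Oc1cc(CC(=O)CCCCC)c(C(=O)O)c(OC)c1 | target

**Step count and risks**

Total steps: 12. Longest linear sequence: 9 steps (1, 2, 3, 7, 8, 9, 10, 11, 12).

Steps most likely to fail:

Step 5. The amide base may metalate a benzylic ether CH2 or the position between the two ether oxygens, bromine may migrate between ring positions, or the aryne may be intercepted by the amide or by aryllithium 10 before the Grignard reagent reaches it. The fallback separates the two bond formations and avoids the aryne. Starting from 8, a Kumada coupling with Grignard reagent 6 (PdCl2(dppf) cat., THF) should give 1,3-bis(benzyloxy)-5-(2-methylideneheptyl)benzene F1. Vilsmeier–Haack formylation (POCl3, DMF) at one of the two equivalent positions ortho to the side chain and para to an ether should give 2,4-bis(benzyloxy)-6-(2-methylideneheptyl)benzaldehyde F2. Pinnick oxidation (NaClO2, NaH2PO4, 2-methylbut-2-ene, t-BuOH/H2O) returns to the route at 13.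

Step 7. Lithiation next to the silyloxy group, attack of butyllithium at silicon, or protonation of the arylmagnesium before carboxylation would erode regiochemical purity or conversion. The fallback installs the carboxyl first and the side chain second, without an aryne. Starting from 15, lithiation as in step 7 to 16 and carboxylation at −78 °C before any warming should give 2-fluoro-6-methoxy-4-[(triisopropylsilyl)oxy]benzoic acid F3. Carboxylate-directed nucleophilic aromatic substitution of the fluoride by excess Grignard reagent 6 (THF, 0 °C to rt), fluoride being displaced in preference to methoxide, returns to the route at 19.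

Step 10. Acyl transfer from the O-acylisourea of the 2,6-disubstituted acid may be slow enough for rearrangement to the N-acylurea to take over. The fallback replaces in situ activation by an isolated acyl halide. Starting from 13, 1-chloro-N,N,2-trimethylprop-1-en-1-amine (CH2Cl2, 0 °C to rt, neutral so that no HCl adds to the alkene) should give 2,4-bis(benzyloxy)-6-(2-methylideneheptyl)benzoyl chloride F4. Acylation of phenol 21 by F4 (Et3N, DMAP, CH2Cl2) returns to the route at 22.

**Further compounds**

F1 | step 5 | 1,3-bis(benzyloxy)-5-(2-methylideneheptyl)benzene | CCCCCC(=C)Cc1cc(OCc2ccccc2)cc(OCc2ccccc2)c1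
F2 | step 5 | 2,4-bis(benzyloxy)-6-(2-methylideneheptyl)benzaldehyde | CCCCCC(=C)Cc1cc(OCc2ccccc2)cc(OCc2ccccc2)c1C=O
F3 | step 7 | 2-fluoro-6-methoxy-4-[(triisopropylsilyl)oxy]benzoic acid | COc1cc(O[Si](C(C)C)(C(C)C)C(C)C)cc(F)c1C(=O)O
F4 | step 10 | 2,4-bis(benzyloxy)-6-(2-methylideneheptyl)benzoyl chloride | CCCCCC(=C)Cc1cc(OCc2ccccc2)cc(OCc2ccccc2)c1C(=O)Cl
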